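**Retrosynthetic overview**
1. Rings: A = β-triketone ring fused to the pyran, B = dihydropyran, C = pendant enol-triketone ring on C2. Ring C is grown on an acetate side chain at C2 by a two-carbon ring expansion of 2,2,4,4-tetramethylcyclobutane-1,3-dione (four to six members); the same operation re-closes ring B (O1–C2) and sets C2.
2. Enabling feature: the C(=O)–CMe2–C(=O)–CMe2 run of ring C is the strained cyclobutanedione itself. The ester α-carbon (the ring C carbon bonded to C2) adds to one of its carbonyls, the C(O)–CMe2 bond opens to an enolate, and this enolate lies six atoms from the ester carbonyl. The oxygen on C2, held as an alkoxide, blocks β-elimination meanwhile.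
3. The β-hydroxy ester comes from an acetate aldol on a lactol. The lactol comes from an organocatalytic Michael addition/lactolisation of isovaleraldehyde with 3-methylbutylidene-syncarpic acid, which sets C3 and C4.
4. Order of ring formation: ring A (purchased), ring B as lactol (step 2, opened in step 3), ring C (step 4, four to six), ring B again (step 4).

Key step: step 4

Remark: syncarpic acid, isovaleraldehyde, methyl acetate and 2,2,4,4-tetramethylcyclobutane-1,3-dione are taken as purchasable; C2, C3, C4 follow the chromene numbering of the target (O1, C2 bearing ring C, C3 isopropyl, C4 isobutyl), whose substituents are 2,3-cis and 3,4-trans.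

**Step 1**
Reactants: 1 syncarpic acid (2,2,4,4-tetramethylcyclohexane-1,3,5-trione); 2 isovaleraldehyde (3-methylbutanal)
Product: 3 2,2,4,4-tetramethyl-6-(3-methylbutylidene)cyclohexane-1,3,5-trione
Conditions: 2 (1.05 equiv), L-proline (10 mol %), CH2Cl2, 0 °C to rt; short silica plug, used at once
Reagents that add atoms: none
Why: Knoevenagel condensation of the cyclic β-triketone with the aldehyde through the proline iminium ion should give the alkylidene triketone; no stereocentre forms, and the symmetric ring removes any E/Z question.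

**Step 2**
Reactants: 3 2,2,4,4-tetramethyl-6-(3-methylbutylidene)cyclohexane-1,3,5-trione; 2 isovaleraldehyde
Product: 5 (2RS,3S,4S)-2-hydroxy-4-isobutyl-3-isopropyl-6,6,8,8-tetramethyl-3,4-dihydro-2H-chromene-5,7(6H,8H)-dione, via open-chain Michael aldehyde 4 (not isolated)
Conditions: 2 (3 equiv), (R)-α,α-diphenylprolinol trimethylsilyl ether (10 mol %), PhCO2H (10 mol %), toluene, 0 °C; moist silica work-up
Reagents that add atoms: none
Why: Enamine-mediated Michael addition (formally an inverse-electron-demand oxa-Diels–Alder reaction) of the E-enamine of 2 to the doubly activated alkylidene 3, then hydrolysis and hemiacetal closure, is a well-precedented class for diarylprolinol silyl ethers; the CPh2(OSiMe3) group shields one enamine face so that C3 should become S with the R catalyst, the synclinal transition state should give the syn adduct (3,4-trans, C4 S), and the anomeric carbon stays a mixture that is erased later.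

**Step 3**
Reactants: 5 lactol from step 2; 6 methyl acetate
Product: 7 methyl (3RS,4S,5S)-3-hydroxy-5-(2-hydroxy-3,3,5,5-tetramethyl-4,6-dioxocyclohex-1-en-1-yl)-7-methyl-4-(propan-2-yl)octanoate
Conditions: 6 (3.2 equiv), LiN(i-Pr)2 (3.0 equiv), THF, −78 °C; then 5, −78 °C; AcOH quench at −78 °C; neutral work-up, used without acidic chromatography
Reagents that add atoms: none
Why: Aldol addition of a lithium ester enolate to the aldehyde released when the lithium lactolate ring-opens (the ring A enolate is the leaving group) should give the β-hydroxy ester; the new carbinol centre forms as a mixture that step 4 erases, and at −78 °C addition should outrun enolisation so that C3 and C4 are kept.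

**Step 4**
Reactants: 7 β-hydroxy ester from step 3; 8 2,2,4,4-tetramethylcyclobutane-1,3-dione
Product: 13 ericifolione, via cyclobutanol adduct 9 (not isolated), via acyclic triketo ester 10 (not isolated), via ring-expanded carbinol 11 (not isolated), via alkylidene triketone 12 (not isolated)
Conditions: LiN(i-Pr)2 (3.3 equiv), THF, −78 to −30 °C; 8 (1.1 equiv), −78 to 0 °C; LiN(i-Pr)2 (1.5 equiv), 0 °C to rt; 2 M HCl; then p-TsOH (10 mol %), toluene, 50 °C
Reagents that add atoms: none
Why: Proposed new method: the trilithio derivative of 7 (ring A enolate, C2 alkoxide, ester enolate; a Fráter–Seebach-type species) should add through its ester α-carbon to one carbonyl of 8, and the strained cyclobutanolate 9 should open by retro-Claisen cleavage of a C(O)–CMe2 bond to the acyclic triketo ester 10 as its isopropyl-ketone enolate, which acylates on the methyl ester (Dieckmann condensation, 6-exo-trig, loss of methoxide; the extra base re-forms this enolate if proton transfer to the β-keto ester intervenes) to give the six-membered trione 11, a net insertion of the ester C–C(=O) unit into the four-membered ring. The closest known reaction types are the ring-opening C-acylation of carbanions by 2,2,4,4-tetramethylcyclobutane-1,3-dione, the Dieckmann cyclisation of 3,5-dioxo esters to syncarpic-acid-type triones and the aldol and alkylation chemistry of β-hydroxy ester dianions. On acidification 11 should dehydrate to the alkylidene triketone 12 (Knoevenagel-type elimination), and an enol oxygen of ring A should close ring B by 6-exo-trig oxa-Michael addition. C3 and C4 are carried unchanged from 7 because neither is deprotonated, while C2 is set under thermodynamic control through the reversible oxa-Michael addition: the expected favoured isomer has the C4 isobutyl pseudoaxial (away from the C5 carbonyl), the C3 isopropyl axial and anti to it, and ring C equatorial, which is the 2,3-cis/3,4-trans target. The step needs C-attack of the ester enolate over O-acylation and must avoid β-elimination; the C2 alkoxide (no leaving group), the higher nucleophilicity of the ester enolate at −78 °C and only a slight excess of 8 should secure both.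

**Compound list**
1 | syncarpic acid (2,2,4,4-tetramethylcyclohexane-1,3,5-trione) | CC1(C)C(=O)CC(=O)C(C)(C)C1=O | starting material
2 | isovaleraldehyde (3-methylbutanal) | CC(C)CC=O | starting material
3 | 2,2,4,4-tetramethyl-6-(3-methylbutylidene)cyclohexane-1,3,5-trione | CC(C)CC=C1C(=O)C(C)(C)C(=O)C(C)(C)C1=O | intermediate
4 | (2S,3S)-3-(2-hydroxy-3,3,5,5-tetramethyl-4,6-dioxocyclohex-1-en-1-yl)-5-methyl-2-(propan-2-yl)hexanal | CC(C)C[C@H](C1=C(O)C(C)(C)C(=O)C(C)(C)C1=O)[C@@H](C=O)C(C)C | intermediate (not isolated)
5 | (2RS,3S,4S)-2-hydroxy-4-isobutyl-3-isopropyl-6,6,8,8-tetramethyl-3,4-dihydro-2H-chromene-5,7(6H,8H)-dione | CC(C)C[C@@H]1C2=C(OC(O)[C@H]1C(C)C)C(C)(C)C(=O)C(C)(C)C2=O | intermediate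
6 | methyl acetate | COC(C)=O | starting material
7 | methyl (3RS,4S,5S)-3-hydroxy-5-(2-hydroxy-3,3,5,5-tetramethyl-4,6-dioxocyclohex-1-en-1-yl)-7-methyl-4-(propan-2-yl)octanoate | CC(C)C[C@H](C1=C(O)C(C)(C)C(=O)C(C)(C)C1=O)[C@@H](C(O)CC(=O)OC)C(C)C | intermediate
8 | 2,2,4,4-tetramethylcyclobutane-1,3-dione | CC1(C)C(=O)C(C)(C)C1=O | starting material
9 | methyl (4S,5S)-3-hydroxy-2-(1-hydroxy-2,2,4,4-tetramethyl-3-oxocyclobutyl)-5-(2-hydroxy-3,3,5,5-tetramethyl-4,6-dioxocyclohex-1-en-1-yl)-7-methyl-4-(propan-2-yl)octanoate, C2 and C3 as mixtures | CC(C)C[C@H](C1=C(O)C(C)(C)C(=O)C(C)(C)C1=O)[C@@H](C(O)C(C(=O)OC)C2(O)C(C)(C)C(=O)C2(C)C)C(C)C | intermediate (not isolated)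
10 | methyl 2-[(2S,3S)-1-hydroxy-3-(2-hydroxy-3,3,5,5-tetramethyl-4,6-dioxocyclohex-1-en-1-yl)-5-methyl-2-(propan-2-yl)hexyl]-4,4,6-trimethyl-3,5-dioxoheptanoate, carbinol and α-carbon as mixtures | CC(C)C[C@H](C1=C(O)C(C)(C)C(=O)C(C)(C)C1=O)[C@@H](C(O)C(C(=O)OC)C(=O)C(C)(C)C(=O)C(C)C)C(C)C | intermediate (not isolated)
11 | 3-hydroxy-2-[(2S,3S)-1-hydroxy-3-(2-hydroxy-3,3,5,5-tetramethyl-4,6-dioxocyclohex-1-en-1-yl)-5-methyl-2-(propan-2-yl)hexyl]-4,4,6,6-tetramethylcyclohex-2-ene-1,5-dione, carbinol as mixture | CC(C)C[C@H](C1=C(O)C(C)(C)C(=O)C(C)(C)C1=O)[C@@H](C(O)C2=C(O)C(C)(C)C(=O)C(C)(C)C2=O)C(C)C | intermediate (not isolated)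
12 | 2-[(2R,3S)-3-(2-hydroxy-3,3,5,5-tetramethyl-4,6-dioxocyclohex-1-en-1-yl)-5-methyl-2-(propan-2-yl)hexylidene]-4,4,6,6-tetramethylcyclohexane-1,3,5-trione (same spatial arrangement as in 7; the descriptor changes by priority only) | CC(C)C[C@H](C1=C(O)C(C)(C)C(=O)C(C)(C)C1=O)[C@@H](C=C2C(=O)C(C)(C)C(=O)C(C)(C)C2=O)C(C)C | intermediate (not isolated)
13 | ericifolione, (2R,3S,4S)-2-(2-hydroxy-3,3,5,5-tetramethyl-4,6-dioxocyclohex-1-en-1-yl)-4-isobutyl-3-isopropyl-6,6,8,8-tetramethyl-3,4-dihydro-2H-chromene-5,7(6H,8H)-dione | CC(C)C[C@@H]1C2=C(O[C@@H](C3=C(O)C(C)(C)C(=O)C(C)(C)C3=O)[C@H]1C(C)C)C(C)(C)C(=O)C(C)(C)C2=O | target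

**Count**
Total steps: 4. Longest linear sequence: 4 steps (1 to 3 to 5 to 7 to 13).

**Steps most likely to fail**

Step 4 (proposed method). The hindered trianion may fail to form the C–C bond to the cyclobutanedione carbonyl, the C2 alkoxide may be acylated instead, or the sequence may stall at the open-chain stage when proton transfer quenches the tertiary enolate before Dieckmann closure. Fallback with known chemistry: ring C would be brought in as the finished six-membered ring. Setting out from 5 and 1, an amine-catalysed Knoevenagel condensation (piperidine/AcOH or L-proline, CH2Cl2 or toluene, rt to 40 °C) of the open aldehyde form 4 with 1 should give 12, which closes by oxa-Michael addition and equilibrates at C2 to 13. The fallback comes back to the route at 13 and makes no compound outside the list (entry F0).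

Step 2. Facial discrimination in the enamine addition may be insufficient, and a racemic background reaction of 3 through its dienol may erode the enantiomeric purity. Fallback: racemic synthesis and resolution. Setting out from 3 and 2, pyrrolidine/AcOH catalysis in CH2Cl2 should give the trans lactol as the racemate, that is 5 together with its enantiomer, (2RS,3R,4R)-lactol F1. Acetalisation with (1R,2S,5R)-(−)-menthol (p-TsOH cat., toluene, 4 Å sieves) should give the diastereomeric menthyl acetal of 5, F2, and menthyl acetal of the enantiomer, F3, to be separated by chromatography or crystallisation. Hydrolysis of F2 (aq. HCl, THF) returns to the route at 5.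

Step 1. The Knoevenagel product may over-react during formation and isolation, by a second Michael addition of 1 or by self-condensation through its dienol tautomer. Fallback: a storable surrogate. Setting out from 1 and 2, piperidine (1.1 equiv) in CH2Cl2 should give the Mannich base 2-[3-methyl-1-(piperidin-1-yl)butyl]syncarpic acid, F4. Under the acid cocatalyst of step 2 this should lose piperidine and release 3 in the flask, so the route is rejoined at 3.

**Further compounds**
F0 | step 4 | none | none
F1 | step 2 | (2RS,3R,4R)-2-hydroxy-4-isobutyl-3-isopropyl-6,6,8,8-tetramethyl-3,4-dihydro-2H-chromene-5,7(6H,8H)-dione (enantiomer of 5) | CC(C)C[C@H]1C2=C(OC(O)[C@@H]1C(C)C)C(C)(C)C(=O)C(C)(C)C2=O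
F2 | step 2 | (3S,4S)-4-isobutyl-3-isopropyl-2-[(1R,2S,5R)-menthyloxy]-6,6,8,8-tetramethyl-3,4-dihydro-2H-chromene-5,7(6H,8H)-dione | CC(C)C[C@@H]1C2=C(OC(O[C@@H]3C[C@H](C)CC[C@H]3C(C)C)[C@H]1C(C)C)C(C)(C)C(=O)C(C)(C)C2=O
F3 | step 2 | (3R,4R)-4-isobutyl-3-isopropyl-2-[(1R,2S,5R)-menthyloxy]-6,6,8,8-tetramethyl-3,4-dihydro-2H-chromene-5,7(6H,8H)-dione | CC(C)C[C@H]1C2=C(OC(O[C@@H]3C[C@H](C)CC[C@H]3C(C)C)[C@@H]1C(C)C)C(C)(C)C(=O)C(C)(C)C2=O
F4 | step 1 | 3-hydroxy-4,4,6,6-tetramethyl-2-[3-methyl-1-(piperidin-1-yl)butyl]cyclohex-2-ene-1,5-dione (racemic) | CC(C)CC(N1CCCCC1)C1=C(O)C(C)(C)C(=O)C(C)(C)C1=O
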